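**Retrosynthetic overview**

1. The strategy rests on ring B (C1'–C6', joined through C1' to C2 of the benzofuran): a resorcinol monomethyl ether with a free OH at C2' (ortho to C1') and OMe at C4' (para to C1'). A vinylketene carbonyl and methoxyacetylene deliver exactly this free-phenol/methyl-ether pair.
2. Ring B (bonds C1'–C2', C2'–C3', C4'–C5') is disconnected to a benzofuran-2-yl α'-diazo enone and methoxyacetylene (photochemical Danheiser benzannulation), with the C6 hydroxyl held as a triisopropylsilyl ether.
3. The diazo enone comes from the 3-methoxybenzofuran-2-carbaldehyde by Wittig olefination with an acetonylidene ylide and detrifluoroacetylative diazo transfer.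
4. The furan ring C (C2–C3 bond) comes from Dieckmann closure of an aryloxyacetate onto a salicylate ester; the C5 prenyl group is put on the bromosalicylate by Stille coupling.
5. Ring order: ring A is bought, ring C is closed next, ring B is built last; desilylation ends the route.

Key step: step 11

Assumption: the conjugated diazo enone of the key step is taken to absorb near 365 nm, where the benzannulation product absorbs only weakly; methoxyacetylene (bp about 23 °C) is made fresh and used as a cold solution.

In the names below, BF stands for the 3-methoxy-5-(3-methylbut-2-enyl)-6-(triisopropylsilyloxy)benzofuran-2-yl group.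

**Route**

Step 1
Reactants: 1 methyl 5-bromo-2,4-dihydroxybenzoate
Product: 2 methyl 5-bromo-2-hydroxy-4-(triisopropylsilyloxy)benzoate
Conditions: i-Pr3SiCl, imidazole, DMF, 0 °C to 20 °C
Reagents that add atoms: triisopropylsilyl chloride, CC(C)[Si](Cl)(C(C)C)C(C)C
Why: Imidazole-mediated O-silylation; the 2-OH is locked in a hydrogen bond to the ester carbonyl and is poorly nucleophilic, so the bulky silyl chloride should take the more acidic, unchelated 4-OH.

Step 2
Reactants: 2 methyl 5-bromo-2-hydroxy-4-(triisopropylsilyloxy)benzoate; 3 tributyl(3-methylbut-2-enyl)stannane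
Product: 4 methyl 2-hydroxy-5-(3-methylbut-2-enyl)-4-(triisopropylsilyloxy)benzoate
Conditions: Pd(PPh3)4 (5 mol%), DMF, 100 °C, degassed, no fluoride
Reagents that add atoms: none
Why: Stille cross-coupling of an aryl bromide with an allylic stannane; the allylpalladium intermediate should reductively eliminate from its less hindered primary terminus to give the linear prenyl group, and the neutral conditions spare the phenol, ester and aryl silyl ether.

Step 3
Reactants: 4 methyl 2-hydroxy-5-(3-methylbut-2-enyl)-4-(triisopropylsilyloxy)benzoate; 5 methyl bromoacetate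
Product: 6 methyl 2-(2-methoxy-2-oxoethoxy)-5-(3-methylbut-2-enyl)-4-(triisopropylsilyloxy)benzoate
Conditions: K2CO3, acetone, 55 °C
Reagents that add atoms: none
Why: Williamson ether synthesis at the only free hydroxyl; the α-bromo ester is reactive enough for the hydrogen-bonded phenoxide under mild heterogeneous carbonate conditions that the hindered aryl silyl ether should survive, and a methyl ester is chosen so that both esters match in the next step.

Step 4
Reactants: 6 methyl 2-(2-methoxy-2-oxoethoxy)-5-(3-methylbut-2-enyl)-4-(triisopropylsilyloxy)benzoate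
Product: 7 methyl 3-hydroxy-5-(3-methylbut-2-enyl)-6-(triisopropylsilyloxy)benzofuran-2-carboxylate
Conditions: LiN(SiMe3)2 (2.2 equiv), THF, −78 °C to 0 °C; then AcOH
Reagents that add atoms: none
Why: Dieckmann condensation; the aryloxyacetate enolate attacks the ortho benzoate (5-exo-trig), methoxide leaves, and deprotonation of the β-keto ester to the aromatic 3-oxidobenzofuran drives the closure, while the non-nucleophilic amide base leaves the silyl ether alone.

Step 5
Reactants: 7 methyl 3-hydroxy-5-(3-methylbut-2-enyl)-6-(triisopropylsilyloxy)benzofuran-2-carboxylate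
Product: 8 methyl 3-methoxy-5-(3-methylbut-2-enyl)-6-(triisopropylsilyloxy)benzofuran-2-carboxylate
Conditions: Me2SO4, K2CO3, acetone, 50 °C
Reagents that add atoms: dimethyl sulfate, COS(=O)(=O)OC
Why: O-alkylation of the enol of a cyclic β-keto ester with a hard electrophile; alkylation at C2 would destroy the furan aromaticity, so methylation should go on oxygen.

Step 6
Reactants: 8 methyl 3-methoxy-5-(3-methylbut-2-enyl)-6-(triisopropylsilyloxy)benzofuran-2-carboxylate
Product: 9 BF-methanol, that is [3-methoxy-5-(3-methylbut-2-enyl)-6-(triisopropylsilyloxy)benzofuran-2-yl]methanol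
Conditions: i-Bu2AlH (2.5 equiv), CH2Cl2, −78 °C to −20 °C; aq. potassium sodium tartrate
Reagents that add atoms: none
Why: Hydride reduction of an ester to the primary alcohol; the aryl silyl ether, the trisubstituted alkene and the enol ether are inert to i-Bu2AlH, and the neutral tartrate work-up avoids acid on the furfuryl-type alcohol.

Step 7
Reactants: 9 BF-methanol
Product: 10 BF-carbaldehyde, that is 3-methoxy-5-(3-methylbut-2-enyl)-6-(triisopropylsilyloxy)benzofuran-2-carbaldehyde
Conditions: MnO2 (activated, excess), CH2Cl2, 20 °C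
Reagents that add atoms: none
Why: MnO2 oxidation of a heterobenzylic alcohol stops at the aldehyde under neutral conditions and leaves the prenyl alkene untouched.

Step 8
Reactants: 10 BF-carbaldehyde; 11 1-(triphenylphosphoranylidene)propan-2-one
Product: 12 (E)-4-BF-but-3-en-2-one
Conditions: toluene, 100 °C
Reagents that add atoms: none
Why: Wittig olefination with a stabilised acyl ylide should give the E-enone selectively, and its neutral conditions avoid the aqueous base of an aldol condensation, which would endanger the aryl silyl ether.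

Step 9
Reactants: 12 (E)-4-BF-but-3-en-2-one
Product: 14 (E)-1-diazo-4-BF-but-3-en-2-one, via trifluoroacetyl diketone 13 (not isolated)
Conditions: LiN(SiMe3)2, THF, −78 °C; CF3CO2CH2CF3; cold dilute aq. HCl wash; then MsN3, Et3N, H2O (1 equiv), MeCN, 20 °C
Reagents that add atoms: 2,2,2-trifluoroethyl trifluoroacetate, O=C(OCC(F)(F)F)C(F)(F)F (its CF3CO group is in 13 only); methanesulfonyl azide, CS(=O)(=O)N=[N+]=[N-]
Why: Detrifluoroacetylative diazo transfer (Danheiser variant of the Regitz reaction); the methyl group is the only enolisable site, Claisen trifluoroacetylation activates it, and the sulfonyl azide transfers N2 while the trifluoroacetyl group leaves on the sulfonamide nitrogen, a sequence established for benzylideneacetone-type enones.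

Step 10
Reactants: 15 chloroacetaldehyde dimethyl acetal
Product: 17 methoxyacetylene, via sodium methoxyacetylide 16 (not isolated)
Conditions: NaNH2 (3 equiv), liquid NH3, −33 °C; then cold saturated aq. NaCl, −70 °C; distilled into cold ClCH2CH2Cl
Reagents that add atoms: none
Why: Double base-induced elimination (loss of HCl and of methanol) from an α-chloro acetal gives the sodium alkynolate ether, which is protonated on aqueous quench; this is the classical alkoxyacetylene preparation.

Step 11
Reactants: 14 (E)-1-diazo-4-BF-but-3-en-2-one; 17 methoxyacetylene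
Product: 22 6-triisopropylsilyl ether of the target, via vinylketene 18 (not isolated), via 4-alkenylcyclobutenone 19 (not isolated), via dienylketene 20 (not isolated), via cyclohexa-2,4-dienone 21 (not isolated)
Conditions: 17 (4 equiv), ClCH2CH2Cl (0.05 M, degassed), hv (365 nm), 20 °C; then 80 °C, sealed vessel
Reagents that add atoms: none
Why: Light expels N2 from 14 and Wolff rearrangement (1,2-shift of the alkenyl group) gives vinylketene 18, whose ketene C=C adds methoxyacetylene in a [2+2] cycloaddition to give cyclobutenone 19; reversible four-electron conrotatory opening of 19 gives dienylketene 20, which closes by a thermal six-electron disrotatory electrocyclisation to dienone 21 and tautomerises to phenol 22. This is the photochemical diazo ketone version of the Danheiser benzannulation, a known reaction of α-diazo enones with alkoxyacetylenes, applied here to a heteroaryl-substituted enone. Ring B is the only ring closed: the [2+2] step forms C2'–C3' and C4'–C5', and the six-electron electrocyclic closure forms C1'–C2' between the ketene carbon and the alkene carbon that carries the benzofuran. The sp3 centres of 19 and 21 are transient and racemic and vanish on aromatisation, so the step sets no stereocentre. The selectivity needed is regiochemical: the polarised alkyne bonds through its nucleophilic unsubstituted carbon to the electrophilic ketene carbonyl carbon, which puts OMe para and OH ortho to C1'; the excess electron-rich alkyne should capture the ketene much faster than the remote prenyl alkene does, and only the ring-opened isomer with the alkenyl group turned inward can cyclise while the other recloses to 19, so both funnel to 22.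

Step 12
Reactants: 22 6-triisopropylsilyl ether of the target
Product: 23 target
Conditions: Bu4NF, AcOH (1 equiv each), THF, 0 °C
Reagents that add atoms: none
Why: Fluoride cleavage of an aryl silyl ether, driven by the strong Si–F bond; acetic acid buffering protects the electron-rich bisphenol, and the methyl ethers and the prenyl group are inert.

**Compound list**

1 | methyl 5-bromo-2,4-dihydroxybenzoate | COC(=O)c1cc(Br)c(O)cc1O | starting material
2 | methyl 5-bromo-2-hydroxy-4-(triisopropylsilyloxy)benzoate | COC(=O)c1cc(Br)c(O[Si](C(C)C)(C(C)C)C(C)C)cc1O | intermediate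
3 | tributyl(3-methylbut-2-enyl)stannane | CCCC[Sn](CCCC)(CCCC)CC=C(C)C | starting material
4 | methyl 2-hydroxy-5-(3-methylbut-2-enyl)-4-(triisopropylsilyloxy)benzoate | COC(=O)c1cc(CC=C(C)C)c(O[Si](C(C)C)(C(C)C)C(C)C)cc1O | intermediate
5 | methyl bromoacetate | COC(=O)CBr | starting material
6 | methyl 2-(2-methoxy-2-oxoethoxy)-5-(3-methylbut-2-enyl)-4-(triisopropylsilyloxy)benzoate | COC(=O)COc1cc(O[Si](C(C)C)(C(C)C)C(C)C)c(CC=C(C)C)cc1C(=O)OC | intermediate
7 | methyl 3-hydroxy-5-(3-methylbut-2-enyl)-6-(triisopropylsilyloxy)benzofuran-2-carboxylate | COC(=O)c1oc2cc(O[Si](C(C)C)(C(C)C)C(C)C)c(CC=C(C)C)cc2c1O | intermediate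
8 | methyl 3-methoxy-5-(3-methylbut-2-enyl)-6-(triisopropylsilyloxy)benzofuran-2-carboxylate | COC(=O)c1oc2cc(O[Si](C(C)C)(C(C)C)C(C)C)c(CC=C(C)C)cc2c1OC | intermediate
9 | [3-methoxy-5-(3-methylbut-2-enyl)-6-(triisopropylsilyloxy)benzofuran-2-yl]methanol | OCc1oc2cc(O[Si](C(C)C)(C(C)C)C(C)C)c(CC=C(C)C)cc2c1OC | intermediate
10 | 3-methoxy-5-(3-methylbut-2-enyl)-6-(triisopropylsilyloxy)benzofuran-2-carbaldehyde | O=Cc1oc2cc(O[Si](C(C)C)(C(C)C)C(C)C)c(CC=C(C)C)cc2c1OC | intermediate
11 | 1-(triphenylphosphoranylidene)propan-2-one | CC(=O)C=P(c1ccccc1)(c1ccccc1)c1ccccc1 | starting material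
12 | (E)-4-[3-methoxy-5-(3-methylbut-2-enyl)-6-(triisopropylsilyloxy)benzofuran-2-yl]but-3-en-2-one | CC(=O)/C=C/c1oc2cc(O[Si](C(C)C)(C(C)C)C(C)C)c(CC=C(C)C)cc2c1OC | intermediate
13 | (E)-1,1,1-trifluoro-6-[3-methoxy-5-(3-methylbut-2-enyl)-6-(triisopropylsilyloxy)benzofuran-2-yl]hex-5-ene-2,4-dione | O=C(CC(=O)C(F)(F)F)/C=C/c1oc2cc(O[Si](C(C)C)(C(C)C)C(C)C)c(CC=C(C)C)cc2c1OC | intermediate (not isolated)
14 | (E)-1-diazo-4-[3-methoxy-5-(3-methylbut-2-enyl)-6-(triisopropylsilyloxy)benzofuran-2-yl]but-3-en-2-one | [N-]=[N+]=CC(=O)/C=C/c1oc2cc(O[Si](C(C)C)(C(C)C)C(C)C)c(CC=C(C)C)cc2c1OC | intermediate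
15 | chloroacetaldehyde dimethyl acetal | COC(CCl)OC | starting material
16 | sodium methoxyacetylide | [Na+].[C-]#COC | intermediate (not isolated)
17 | methoxyacetylene | COC#C | intermediate
18 | (E)-4-[3-methoxy-5-(3-methylbut-2-enyl)-6-(triisopropylsilyloxy)benzofuran-2-yl]buta-1,3-dien-1-one (vinylketene) | O=C=C/C=C/c1oc2cc(O[Si](C(C)C)(C(C)C)C(C)C)c(CC=C(C)C)cc2c1OC | intermediate (not isolated)
19 | racemic 3-methoxy-4-[(E)-2-[3-methoxy-5-(3-methylbut-2-enyl)-6-(triisopropylsilyloxy)benzofuran-2-yl]ethenyl]cyclobut-2-en-1-one | COC1=CC(=O)C1/C=C/c1oc2cc(O[Si](C(C)C)(C(C)C)C(C)C)c(CC=C(C)C)cc2c1OC | intermediate (not isolated)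
20 | (3E,5E)-3-methoxy-6-[3-methoxy-5-(3-methylbut-2-enyl)-6-(triisopropylsilyloxy)benzofuran-2-yl]hexa-1,3,5-trien-1-one (dienylketene; ketene carbon and alkenyl group cis across C3=C4) | O=C=C/C(OC)=C\C=C\c1oc2cc(O[Si](C(C)C)(C(C)C)C(C)C)c(CC=C(C)C)cc2c1OC | intermediate (not isolated)
21 | racemic 3-methoxy-6-[3-methoxy-5-(3-methylbut-2-enyl)-6-(triisopropylsilyloxy)benzofuran-2-yl]cyclohexa-2,4-dien-1-one | COC1=CC(=O)C(C=C1)c1oc2cc(O[Si](C(C)C)(C(C)C)C(C)C)c(CC=C(C)C)cc2c1OC | intermediate (not isolated)
22 | 5-methoxy-2-[3-methoxy-5-(3-methylbut-2-enyl)-6-(triisopropylsilyloxy)benzofuran-2-yl]phenol | COc1ccc(-c2oc3cc(O[Si](C(C)C)(C(C)C)C(C)C)c(CC=C(C)C)cc3c2OC)c(O)c1 | intermediate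
23 | 2-(2-hydroxy-4-methoxyphenyl)-3-methoxy-5-(3-methylbut-2-enyl)benzofuran-6-ol | COc1ccc(-c2oc3cc(O)c(CC=C(C)C)cc3c2OC)c(O)c1 | target

**Step count**

Total: 12 steps. Longest linear sequence: 11 steps (steps 1 to 9, 11 and 12, from compound 1); step 10 is a one-step side branch.

**Steps most likely to fail**

Step 11 (benzannulation). The light may be absorbed by the alkenylbenzofuran chromophore or by the growing 2-arylbenzofuran product, leading to E/Z isomerisation, photodimerisation or decomposition in place of the Wolff rearrangement. The vinylketene may also acylate the newly formed phenol, and methoxyacetylene may polymerise before it traps the ketene. The fallback gives up the annulation and makes the C2–C1' bond by cross-coupling. It sets out from ester 8. Hydrolysis with Me3SnOH (ClCH2CH2Cl, 80 °C) would give 3-methoxy-5-(3-methylbut-2-enyl)-6-(triisopropylsilyloxy)benzofuran-2-carboxylic acid F1. Protodecarboxylation with Ag2CO3 and AcOH (catalytic, DMSO, 120 °C) would give 3-methoxy-5-(3-methylbut-2-enyl)-6-(triisopropylsilyloxy)benzofuran F2. Deprotonation at C2 with n-BuLi (THF, −78 °C) and ZnCl2 would give [3-methoxy-5-(3-methylbut-2-enyl)-6-(triisopropylsilyloxy)benzofuran-2-yl]zinc chloride F3. Negishi coupling (Pd(OAc)2, SPhos, THF, 60 °C) with (2-bromo-5-methoxyphenoxy)triisopropylsilane F4, made from 2-bromo-5-methoxyphenol with i-Pr3SiCl and imidazole, would give the target's 2',6-bis(triisopropylsilyl) ether F5. Bu4NF would then remove both silyl groups, and the fallback comes back to the route at target 23.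

Step 2 (Stille prenylation). Allylic transposition during transmetalation and reductive elimination may deliver the 1,1-dimethylallyl isomer, and oxidative addition next to the bulky silyl ether may be slow enough for protodebromination to compete. The fallback sets out from bromide 2. Stille coupling with allyltributylstannane (Pd(PPh3)4, DMF, 100 °C), which has no regiochemical ambiguity, would give methyl 2-hydroxy-5-(prop-2-enyl)-4-(triisopropylsilyloxy)benzoate F6. Olefin cross-metathesis with excess 2-methylbut-2-ene (second-generation Grubbs catalyst, CH2Cl2, 40 °C) would convert the allyl group into the prenyl group, and the fallback comes back to the route at compound 4.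

Step 6 (ester to alcohol). The furfuryl-type alcohol 9 may ionise (loss of water assisted by the ring oxygen and the 3-methoxy group) during work-up or chromatography and then self-condense. The fallback avoids the alcohol oxidation state. It sets out from ester 8. Aminolysis with MeNH(OMe)·HCl and i-PrMgCl (THF, −20 °C) would give N-methoxy-N-methyl-3-methoxy-5-(3-methylbut-2-enyl)-6-(triisopropylsilyloxy)benzofuran-2-carboxamide F7. Partial reduction with i-Bu2AlH (THF, −78 °C) stops at the chelated tetrahedral intermediate, and the fallback comes back to the route at aldehyde 10, so that step 7 is not needed.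

**Further compounds**

F1 | step 11 | 3-methoxy-5-(3-methylbut-2-enyl)-6-(triisopropylsilyloxy)benzofuran-2-carboxylic acid | OC(=O)c1oc2cc(O[Si](C(C)C)(C(C)C)C(C)C)c(CC=C(C)C)cc2c1OC
F2 | step 11 | 3-methoxy-5-(3-methylbut-2-enyl)-6-(triisopropylsilyloxy)benzofuran | COc1coc2cc(O[Si](C(C)C)(C(C)C)C(C)C)c(CC=C(C)C)cc12
F3 | step 11 | [3-methoxy-5-(3-methylbut-2-enyl)-6-(triisopropylsilyloxy)benzofuran-2-yl]zinc chloride | COc1c([Zn]Cl)oc2cc(O[Si](C(C)C)(C(C)C)C(C)C)c(CC=C(C)C)cc12
F4 | step 11 | (2-bromo-5-methoxyphenoxy)triisopropylsilane | COc1ccc(Br)c(O[Si](C(C)C)(C(C)C)C(C)C)c1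
F5 | step 11 | 2',6-bis(triisopropylsilyl) ether of the target | COc1ccc(-c2oc3cc(O[Si](C(C)C)(C(C)C)C(C)C)c(CC=C(C)C)cc3c2OC)c(O[Si](C(C)C)(C(C)C)C(C)C)c1
F6 | step 2 | methyl 2-hydroxy-5-(prop-2-enyl)-4-(triisopropylsilyloxy)benzoate | COC(=O)c1cc(CC=C)c(O[Si](C(C)C)(C(C)C)C(C)C)cc1O
F7 | step 6 | N-methoxy-N-methyl-3-methoxy-5-(3-methylbut-2-enyl)-6-(triisopropylsilyloxy)benzofuran-2-carboxamide | CON(C)C(=O)c1oc2cc(O[Si](C(C)C)(C(C)C)C(C)C)c(CC=C(C)C)cc2c1OC
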